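The target is an 18-membered bis(bibenzyl). Ether oxygens join ring A to ring B and ring C to ring D, while CH2–CH2 bridges join ring B to ring C and ring D to ring A. All four bridge carbons are benzylic, and the plan exploits this: each central CH2–CH2 bond is traced back to a CH2–S–CH2 unit. One photolysis in trimethyl phosphite should expel both sulfur atoms and pair the benzylic carbons, shrinking the ring from 20 to 18 members. The precursor is the 20-membered dithiacyclophane with the ring C phenol masked as a MOM ether. Its ring order is fixed by one intermolecular sulfide coupling and one closure with sulfide ion.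

Key step: step 12

Ring labels: A = 1,2,3-trisubstituted methoxy ring; B = meta-linked ring; C = phenol ring; D = para-linked ring.

Remark on the chemistry: the target has no stereocentre, and the 18-membered ring is taken to be conformationally mobile, so no descriptor is needed.

Design remarks:
- The 4-OH of the catechol ester is masked first, so that only O3 can be arylated.
- Both aldehyde-derived carbons belong to the A–D bridge, so that bridge is made first.
- The two remaining ester-derived carbons (rings B and C) cannot be told apart as bromide and thiol. They are therefore brominated together and bridged by a single sulfide ion.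

Step 1
Reactants: 1 2-fluoro-3-methoxybenzaldehyde; 2 methyl 3-hydroxybenzoate
Product: 3 methyl 3-(2-formyl-6-methoxyphenoxy)benzoate
Conditions: K2CO3, DMF, 120 °C
Reagents that add atoms: none
Why: SNAr, in which the ortho formyl group stabilises the anionic sigma adduct at C2 and fluoride is the best leaving group for addition–elimination, so the phenoxide of 2 should displace it while K2CO3 leaves ester and aldehyde alone.

Step 2
Reactants: 4 methyl 3,4-dihydroxybenzoate
Product: 5 methyl 3-hydroxy-4-(methoxymethoxy)benzoate
Conditions: MOMCl (1.0 equiv), K2CO3 (1.0 equiv), acetone, 0 °C to rt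
Reagents that add atoms: chloromethyl methyl ether, COCCl
Why: Regioselective Williamson-type O-alkylation, since the 4-OH is para to the ester and the more acidic, so one equivalent of weak base should form mainly the 4-phenoxide for trapping by MOMCl, with the isomer and the bis-ether removed by chromatography.

Step 3
Reactants: 5 methyl 3-hydroxy-4-(methoxymethoxy)benzoate; 6 4-fluorobenzaldehyde
Product: 7 methyl 3-(4-formylphenoxy)-4-(methoxymethoxy)benzoate
Conditions: K2CO3, DMF, 120 °C
Reagents that add atoms: none
Why: SNAr on a para-formyl-activated aryl fluoride by the only free phenoxide (O3), under basic conditions to which the MOM acetal and the ester are stable.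

Step 4
Reactants: 3 methyl 3-(2-formyl-6-methoxyphenoxy)benzoate
Product: 8 methyl 3-[2-(hydroxymethyl)-6-methoxyphenoxy]benzoate
Conditions: NaBH4, MeOH/THF, 0 °C
Reagents that add atoms: none
Why: Chemoselective borohydride reduction, as NaBH4 at 0 °C reduces the aryl aldehyde quickly whereas the benzoate ester is inert.

Step 5
Reactants: 8 methyl 3-[2-(hydroxymethyl)-6-methoxyphenoxy]benzoate
Product: 9 methyl 3-[2-(bromomethyl)-6-methoxyphenoxy]benzoate
Conditions: PBr3, CH2Cl2, 0 °C
Reagents that add atoms: phosphorus tribromide, BrP(Br)Br
Why: Bromination of a primary benzylic alcohol with PBr3 runs by SN2 displacement of the phosphite ester by bromide, and this fragment holds no acid-labile group that the HBr formed could harm.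

Step 6
Reactants: 7 methyl 3-(4-formylphenoxy)-4-(methoxymethoxy)benzoate
Product: 10 methyl 3-[4-(hydroxymethyl)phenoxy]-4-(methoxymethoxy)benzoate
Conditions: NaBH4, MeOH/THF, 0 °C
Reagents that add atoms: none
Why: Chemoselective borohydride reduction of the aldehyde, with ester and MOM acetal untouched in the mildly basic medium.

Step 7
Reactants: 10 methyl 3-[4-(hydroxymethyl)phenoxy]-4-(methoxymethoxy)benzoate
Product: 11 methyl 3-{4-[(acetylsulfanyl)methyl]phenoxy}-4-(methoxymethoxy)benzoate
Conditions: AcSH, PPh3, DIAD, THF, 0 °C to rt
Reagents that add atoms: thioacetic acid, CC(=O)S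
Why: Mitsunobu reaction, in which the primary benzylic alcohol is activated as its oxyphosphonium salt and displaced by thioacetate under nearly neutral conditions that spare the MOM acetal and deliver sulfur in an air-stable masked form without a halide stage.

Step 8
Reactants: 9 methyl 3-[2-(bromomethyl)-6-methoxyphenoxy]benzoate; 11 methyl 3-{4-[(acetylsulfanyl)methyl]phenoxy}-4-(methoxymethoxy)benzoate
Product: 13 A–D sulfide diester, via ring D thiol 12 (not isolated)
Conditions: K2CO3, dry degassed MeOH/THF, rt, Ar
Reagents that add atoms: none
Why: One-pot thioacetate methanolysis and thiolate SN2 alkylation, where the thiolate of 12 is released only in the presence of bromide 9 and is far more nucleophilic than methanol or carbonate, so the unsymmetrical sulfide should form without disulfide, and ester exchange with methanol is degenerate.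

Step 9
Reactants: 13 A–D sulfide diester
Product: 14 A–D sulfide diol
Conditions: LiAlH4, THF, 0 °C; aqueous work-up
Reagents that add atoms: none
Why: LiAlH4 reduction of both benzoate esters to primary benzylic alcohols, to which the sulfide, the MOM acetal and the aryl ethers are inert.

Step 10
Reactants: 14 A–D sulfide diol
Product: 16 A–D sulfide dibromide, via bis-mesylate 15 (not isolated)
Conditions: MsCl, i-Pr2NEt, THF, −10 °C; then LiBr, 0 °C to rt
Reagents that add atoms: lithium bromide, [Li+].[Br-]; methanesulfonyl chloride, CS(=O)(=O)Cl (its atoms stay only in 15)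
Why: Mesylation followed by Finkelstein-type SN2 displacement with bromide keeps the medium basic to neutral throughout, so the MOM acetal never meets HBr, and the hindered amine should not quaternise on the benzylic halide.

Step 11
Reactants: 16 A–D sulfide dibromide
Product: 19 dithiacyclophane MOM ether, via ring B thiol bromide 17 (not isolated), via ring C thiol bromide 18 (not isolated)
Conditions: 16 in THF and Na2S·9H2O in EtOH/H2O added simultaneously by syringe pump to degassed EtOH, 60 °C, N2, final concentration about 1 mM
Reagents that add atoms: sodium sulfide (used as the nonahydrate), [Na+].[Na+].[S-2]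
Why: Thiacyclophane synthesis by double SN2 with sulfide ion under pseudo-high dilution, in which the first displacement at either bromide gives a bromo thiolate (17 or 18) whose fast, soft intramolecular alkylation closes the same 20-membered ring, so the two ends need no differentiation.

Step 12
Reactants: 19 dithiacyclophane MOM ether
Product: 22 MOM ether of the target, via B–C monosulfide 20 (not isolated), via D–A monosulfide 21 (not isolated)
Conditions: hν (254 nm, low-pressure Hg lamps, quartz), degassed P(OMe)3 as solvent, about 2 mM, Ar, rt
Reagents that add atoms: none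
Why: Light of 254 nm breaks a benzylic C–S bond, the thiyl radical adds to P(OMe)3, and the phosphoranyl radical fragments to (MeO)3P=S and a second benzyl radical, which leaves a tethered benzyl radical pair that collapses to the CH2–CH2 bond. The closest known reaction type is this very one, the photochemical sulfur extrusion of dithiacyclophanes in trialkyl phosphites, used here on a larger and less strained ring. The 18-membered ring is closed by two successive one-atom contractions (20 to 19 to 18 members) through radical–radical recombination and not by an end-to-end cyclisation, and either sulfur may leave first because 20 and 21 both lead to 22. No stereocentre is created. The selectivity needed is recombination inside the molecule over hydrogen abstraction and dimerisation, which is secured by the macrocyclic tether that holds the two radical centres together, by the benzylic stabilisation of all four carbons and by millimolar dilution, while the A–B–C–D order cannot scramble because only one radical pair exists at a time. The MOM acetal, the methyl ether and the two diaryl ethers hold no comparably weak bond and should persist if irradiation is stopped once 20 and 21 are consumed.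

Step 13
Reactants: 22 MOM ether of the target
Product: 23 target phenol CNP0309263.0
Conditions: HCl (aq, catalytic), MeOH/THF, 50 °C
Reagents that add atoms: none
Why: Acid-catalysed acetal exchange (MOM cleavage), in which protonation and loss of the phenol give an oxocarbenium ion that methanol traps as dimethoxymethane, while the aryl methyl ether, the diaryl ethers and the bibenzyl bridges are stable to dilute HCl.

Compound list
1 | 2-fluoro-3-methoxybenzaldehyde | COc1cccc(C=O)c1F | starting material
2 | methyl 3-hydroxybenzoate | COC(=O)c1cccc(O)c1 | starting material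
3 | methyl 3-(2-formyl-6-methoxyphenoxy)benzoate (rings A and B) | COc1cccc(C=O)c1Oc1cccc(c1)C(=O)OC | intermediate
4 | methyl 3,4-dihydroxybenzoate | COC(=O)c1ccc(O)c(O)c1 | starting material
5 | methyl 3-hydroxy-4-(methoxymethoxy)benzoate | COCOc1ccc(cc1O)C(=O)OC | intermediate
6 | 4-fluorobenzaldehyde | O=Cc1ccc(F)cc1 | starting material
7 | methyl 3-(4-formylphenoxy)-4-(methoxymethoxy)benzoate (rings C and D) | COCOc1ccc(cc1Oc1ccc(C=O)cc1)C(=O)OC | intermediate
8 | methyl 3-[2-(hydroxymethyl)-6-methoxyphenoxy]benzoate | COc1cccc(CO)c1Oc1cccc(c1)C(=O)OC | intermediate
9 | methyl 3-[2-(bromomethyl)-6-methoxyphenoxy]benzoate | COc1cccc(CBr)c1Oc1cccc(c1)C(=O)OC | intermediate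
10 | methyl 3-[4-(hydroxymethyl)phenoxy]-4-(methoxymethoxy)benzoate | COCOc1ccc(cc1Oc1ccc(CO)cc1)C(=O)OC | intermediate
11 | methyl 3-{4-[(acetylsulfanyl)methyl]phenoxy}-4-(methoxymethoxy)benzoate | COCOc1ccc(cc1Oc1ccc(CSC(C)=O)cc1)C(=O)OC | intermediate
12 | methyl 4-(methoxymethoxy)-3-[4-(sulfanylmethyl)phenoxy]benzoate (ring D thiol, formed in the flask) | COCOc1ccc(cc1Oc1ccc(CS)cc1)C(=O)OC | intermediate
13 | A–D sulfide diester: methyl 3-{2-[({4-[5-(methoxycarbonyl)-2-(methoxymethoxy)phenoxy]benzyl}sulfanyl)methyl]-6-methoxyphenoxy}benzoate | COc1cccc(CSCc2ccc(Oc3cc(ccc3OCOC)C(=O)OC)cc2)c1Oc1cccc(c1)C(=O)OC | intermediate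
14 | A–D sulfide diol: both CO2Me groups of 13 (rings B and C) replaced by CH2OH | COc1cccc(CSCc2ccc(Oc3cc(CO)ccc3OCOC)cc2)c1Oc1cccc(CO)c1 | intermediate
15 | bis-mesylate of 14 (formed in the flask) | COc1cccc(CSCc2ccc(Oc3cc(COS(C)(=O)=O)ccc3OCOC)cc2)c1Oc1cccc(COS(C)(=O)=O)c1 | intermediate
16 | A–D sulfide dibromide: CH2Br on ring B and on ring C | COc1cccc(CSCc2ccc(Oc3cc(CBr)ccc3OCOC)cc2)c1Oc1cccc(CBr)c1 | intermediate
17 | ring B thiol bromide: CH2SH on ring B, CH2Br on ring C (formed in the flask) | COc1cccc(CSCc2ccc(Oc3cc(CBr)ccc3OCOC)cc2)c1Oc1cccc(CS)c1 | intermediate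
18 | ring C thiol bromide: CH2SH on ring C, CH2Br on ring B (formed in the flask) | COc1cccc(CSCc2ccc(Oc3cc(CS)ccc3OCOC)cc2)c1Oc1cccc(CBr)c1 | intermediate
19 | 20-membered dithiacyclophane MOM ether: ring A–O–ring B–CH2SCH2–ring C(OMOM)–O–ring D–CH2SCH2–ring A | COc1cccc2c1Oc1cccc(c1)CSCc1ccc(OCOC)c(c1)Oc1ccc(cc1)CSC2 | intermediate
20 | 19-membered B–C monosulfide: D–A bridge already CH2CH2 (formed in the flask) | COc1cccc2c1Oc1cccc(c1)CSCc1ccc(OCOC)c(c1)Oc1ccc(cc1)CC2 | intermediate
21 | 19-membered D–A monosulfide: B–C bridge already CH2CH2 (formed in the flask) | COc1cccc2c1Oc1cccc(c1)CCc1ccc(OCOC)c(c1)Oc1ccc(cc1)CSC2 | intermediate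
22 | 18-membered MOM ether of the target | COc1cccc2c1Oc1cccc(c1)CCc1ccc(OCOC)c(c1)Oc1ccc(cc1)CC2 | intermediate
23 | CNP0309263.0, 18-membered bis(bibenzyl) phenol | COc1cccc2c1Oc1cccc(c1)CCc1ccc(O)c(c1)Oc1ccc(cc1)CC2 | target

Total step count: 13.
Longest linear sequence: 10 steps (4 → 5 → 7 → 10 → 11 → 13 → 14 → 16 → 19 → 22 → 23).

Steps most likely to fail

1. Step 12.
   - What may go wrong: the benzyl radical pair may escape recombination through hydrogen abstraction or intermolecular coupling. The second extrusion may stall. Long irradiation may begin to cleave diaryl ether bonds.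
   - Fallback, setting out from 19 and returning at 22: the same two C–C bonds are made by an ionic ring contraction. Oxidation of 19 with mCPBA (CH2Cl2, 0 °C) should give the macrocyclic bis-sulfone F1. A double Ramberg–Bäcklund reaction (CBr2F2, KOH on Al2O3, t-BuOH/CH2Cl2) should give the 18-membered bis-stilbene F2 as a mixture of alkene geometries. The mixture is of no consequence, because hydrogenation (H2, Pd/C, EtOAc) converts both alkenes into the ethano bridges of 22.

2. Step 11.
   - What may go wrong: oligomerisation may compete with ring closure, or sulfide may substitute both bromides before either thiolate cyclises.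
   - Fallback, setting out from 16 and returning at 19: the ring is closed by reversible S–S bond formation and then contracted by one sulfur. KSAc in DMF should give the bis(thioacetate) F3. K2CO3 in degassed MeOH/THF should release the dithiol F4. Oxidation with I2 and Et3N at high dilution should close the 21-membered cyclic disulfide F5, where thiol–disulfide exchange can correct oligomers. Desulfurisation of the disulfide with P(NEt2)3 in warm toluene should deliver 19, the existing A–D sulfide being inert to the aminophosphine.

3. Step 2.
   - What may go wrong: site selectivity between the two phenols may be poor, and over-alkylation may cost material.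
   - Fallback, setting out from 4 and returning at 7: the order of events is reversed and the selectivity principle changed. Double deprotonation of 4 (KOt-Bu, 2.1 equiv, DMSO, Ar) gives a dianion whose 3-oxide is not conjugated with the ester and is the more nucleophilic. SNAr on 6 should therefore give methyl 3-(4-formylphenoxy)-4-hydroxybenzoate F6. The single remaining phenol is then protected without ambiguity (MOMCl, i-Pr2NEt, CH2Cl2) to give 7.

Further compounds
F1 | step 12 | 20-membered bis-sulfone of 19 | COc1cccc2c1Oc1cccc(c1)CS(=O)(=O)Cc1ccc(OCOC)c(c1)Oc1ccc(cc1)CS(=O)(=O)C2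
F2 | step 12 | 18-membered bis-stilbene MOM ether (alkene geometries not defined, both removed by hydrogenation) | COc1cccc2c1Oc1cccc(c1)C=Cc1ccc(OCOC)c(c1)Oc1ccc(cc1)C=C2
F3 | step 11 | A–D sulfide bis(thioacetate) | COc1cccc(CSCc2ccc(Oc3cc(CSC(C)=O)ccc3OCOC)cc2)c1Oc1cccc(CSC(C)=O)c1
F4 | step 11 | A–D sulfide dithiol | COc1cccc(CSCc2ccc(Oc3cc(CS)ccc3OCOC)cc2)c1Oc1cccc(CS)c1
F5 | step 11 | 21-membered cyclic disulfide (B–CH2SSCH2–C, D–CH2SCH2–A) | COc1cccc2c1Oc1cccc(c1)CSSCc1ccc(OCOC)c(c1)Oc1ccc(cc1)CSC2
F6 | step 2 | methyl 3-(4-formylphenoxy)-4-hydroxybenzoate | COC(=O)c1ccc(O)c(Oc2ccc(C=O)cc2)c1
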